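**Remark on the chemistry:** the target has no stereogenic centre and is achiral, so the stereochemical task is the three double-bond geometries: (Z) in the angelate, (Z) in the 2-(acyloxymethyl)but-2-enoate (methyl cis to the ester carbonyl), and (E) in the cinnamyl unit.

**Plan**
- Retrosynthesis cuts first the CH2–CH= bond of the cinnamyl ester (between the ester O–CH2 carbon and the styrenyl CH), then the vinyl C–CO2 bond of the central enoate, then the angelate C–O bond.
- Enabling feature: the ester O–CH2 carbon sits between an acyloxy oxygen and the styrenyl sp2 carbon. It can therefore be made as an oxygen-stabilised acyloxymethyl radical from an O-acylglycolic acid by loss of CO2, and joined to an (E)-styrenyl bromide on nickel.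
- Forward: crotonaldehyde → (Z)-2-iodobut-2-en-1-ol → angelate ester → Pd alkoxycarbonylation with tert-butyl glycolate → acid → N-hydroxyphthalimide ester → Ni-electrocatalytic decarboxylative alkenylation with the bromostyrene made from 3,4-dimethoxycinnamic acid.
- Geometry: the angelate Z comes with angelic acid and is kept by a non-isomerising mixed-anhydride acylation. The central Z comes from the (Z)-iodoenal and is retained in the carbonylation. The E comes from the E-selective bromodecarboxylation and the stereoretentive coupling.

Key step: step 8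

**Step 1**
Reactants: 1 crotonaldehyde ((E)-but-2-enal)
Product: 2 (Z)-2-iodobut-2-enal
Conditions: I2, K2CO3, DMAP (cat.), THF/H2O, rt
Reagents that add atoms: iodine, II
Why: α-iodination of an enal by conjugate addition of DMAP, iodination of the enolate and E1cB loss of DMAP (Baylis–Hillman-type α-halogenation) should give the more stable Z isomer with iodine cis to the methyl group.

**Step 2**
Reactants: 2 (Z)-2-iodobut-2-enal
Product: 3 (Z)-2-iodobut-2-en-1-ol
Conditions: NaBH4, CeCl3·7H2O, MeOH, 0 °C
Reagents that add atoms: none
Why: Luche 1,2-reduction of the enal should leave the vinyl iodide and its geometry untouched.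

**Step 3**
Reactants: 3 (Z)-2-iodobut-2-en-1-ol; 4 angelic acid ((Z)-2-methylbut-2-enoic acid)
Product: 6 (Z)-2-iodobut-2-enyl angelate, via angelic 2,4,6-trichlorobenzoic mixed anhydride 5 (not isolated)
Conditions: 4, 2,4,6-trichlorobenzoyl chloride, Et3N, toluene, rt; then 3, 80 °C (no DMAP)
Reagents that add atoms: 2,4,6-trichlorobenzoyl chloride, O=C(Cl)c1c(Cl)cc(Cl)cc1Cl (its acyl group is carried only by intermediate 5)
Why: Yamaguchi-type mixed-anhydride esterification without a nucleophilic catalyst is the established way to angelate a primary alcohol without Z→E isomerisation to the tiglate, the alcohol attacking the less hindered angeloyl carbonyl.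

**Step 4**
Reactants: 6 (Z)-2-iodobut-2-enyl angelate; 7 tert-butyl glycolate (tert-butyl 2-hydroxyacetate)
Product: 8 2-tert-butoxy-2-oxoethyl (Z)-2-(angeloyloxymethyl)but-2-enoate
Conditions: PdCl2(PPh3)2 (5 mol%), CO (1 atm), 7 (3 equiv), iPr2NEt, DMF, 50 °C
Reagents that add atoms: carbon monoxide, [C-]#[O+]
Why: Pd-catalysed alkoxycarbonylation of an alkenyl iodide (oxidative addition, CO insertion, alcoholysis of the acyl-palladium) proceeds with retention of geometry, so the methyl group should end cis to the new ester carbonyl; C–I insertion should outrun ionisation of the allylic ester under CO.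

**Step 5**
Reactants: 8 2-tert-butoxy-2-oxoethyl (Z)-2-(angeloyloxymethyl)but-2-enoate
Product: 9 2-{[(Z)-2-(angeloyloxymethyl)but-2-enoyl]oxy}acetic acid
Conditions: TFA, CH2Cl2, 0 °C to rt
Reagents that add atoms: none
Why: Acidolysis of the tert-butyl ester through the tert-butyl cation should spare the primary esters and both trisubstituted enoates at this temperature.

**Step 6**
Reactants: 9 2-{[(Z)-2-(angeloyloxymethyl)but-2-enoyl]oxy}acetic acid
Product: 10 1,3-dioxoisoindolin-2-yl 2-{[(Z)-2-(angeloyloxymethyl)but-2-enoyl]oxy}acetate (redox-active ester)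
Conditions: N-hydroxyphthalimide, DIC, CH2Cl2, rt (no DMAP)
Reagents that add atoms: N-hydroxyphthalimide, O=C1c2ccccc2C(=O)N1O
Why: Carbodiimide coupling to the N-hydroxyphthalimide ester is routine, and leaving out DMAP avoids SN2′ attack on the 2-(acyloxymethyl)enoate.

**Step 7**
Reactants: 11 (E)-3,4-dimethoxycinnamic acid
Product: 12 (E)-4-(2-bromovinyl)-1,2-dimethoxybenzene
Conditions: NBS, LiOAc (cat.), MeCN/H2O, rt
Reagents that add atoms: N-bromosuccinimide, O=C1CCC(=O)N1Br
Why: The catalytic Hunsdiecker bromodecarboxylation works best on electron-rich cinnamic acids and should give the (E)-β-bromostyrene.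

**Step 8**
Reactants: 10 redox-active ester; 12 (E)-4-(2-bromovinyl)-1,2-dimethoxybenzene (2 equiv)
Product: 13 Morinin L, (E)-3-(3,4-dimethoxyphenyl)prop-2-enyl (Z)-2-{[(Z)-2-methylbut-2-enoyl]oxymethyl}but-2-enoate
Conditions: NiCl2·6H2O (20 mol%), 2,2′-bipyridine (20 mol%), AgNO3 (0.3 equiv), LiCl, DMF, (+)Mg/(−)RVC, constant current, undivided cell, rt
Reagents that add atoms: none
Why: Ni(0)/bipyridine inserts into the alkenyl C–Br bond with retention, while single-electron reduction of the N-hydroxyphthalimide ester releases phthalimide anion and CO2 to give the acyloxymethyl radical, which the alkenyl-Ni(II) captures before reductive elimination forms the C(sp3)–C(sp2) bond; the cathode returns nickel to its low-valent state and the magnesium anode supplies the electrons. The closest known reaction type is the Ni-catalysed reductive decarboxylative alkenylation of N-hydroxyphthalimide esters with alkenyl halides, here in its electrochemical form with a sacrificial anode and silver-modified cathode. No ring is closed and no stereocentre is formed; the E geometry follows from the bromide, and the mild potential should leave the two Z-enoates unreduced. The step needs chemoselectivity: the primary radical, stabilised by the adjacent acyloxy oxygen, must be trapped by nickel faster than it adds to the two β-methyl-substituted enoates, which are poor radical acceptors and could cyclise only by disfavoured 4-exo or 5-endo modes. Nickel must also prefer the C–Br bond over the allylic C–O bonds of the central ester and of the cinnamyl ester product, which the excess of 12 and stopping the electrolysis once 10 is consumed should secure.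

**Compound list**
1 | crotonaldehyde, (E)-but-2-enal | C/C=C/C=O | starting material
2 | (Z)-2-iodobut-2-enal | C/C=C(\I)C=O | intermediate
3 | (Z)-2-iodobut-2-en-1-ol | C/C=C(\I)CO | intermediate
4 | angelic acid, (Z)-2-methylbut-2-enoic acid | C/C=C(/C)C(=O)O | starting material
5 | angelic 2,4,6-trichlorobenzoic mixed anhydride | C/C=C(/C)C(=O)OC(=O)c1c(Cl)cc(Cl)cc1Cl | intermediate
6 | (Z)-2-iodobut-2-enyl (Z)-2-methylbut-2-enoate | C/C=C(/C)C(=O)OC/C(I)=C/C | intermediate
7 | tert-butyl glycolate | CC(C)(C)OC(=O)CO | starting material
8 | 2-tert-butoxy-2-oxoethyl (Z)-2-(angeloyloxymethyl)but-2-enoate | C/C=C(/C)C(=O)OC/C(=C/C)C(=O)OCC(=O)OC(C)(C)C | intermediate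
9 | 2-{[(Z)-2-(angeloyloxymethyl)but-2-enoyl]oxy}acetic acid | C/C=C(/C)C(=O)OC/C(=C/C)C(=O)OCC(=O)O | intermediate
10 | 1,3-dioxoisoindolin-2-yl 2-{[(Z)-2-(angeloyloxymethyl)but-2-enoyl]oxy}acetate | C/C=C(/C)C(=O)OC/C(=C/C)C(=O)OCC(=O)ON1C(=O)c2ccccc2C1=O | intermediate
11 | (E)-3,4-dimethoxycinnamic acid | COc1ccc(/C=C/C(=O)O)cc1OC | starting material
12 | (E)-4-(2-bromovinyl)-1,2-dimethoxybenzene | COc1ccc(/C=C/Br)cc1OC | intermediate
13 | Morinin L | C/C=C(/C)C(=O)OC/C(=C/C)C(=O)OC/C=C/c1ccc(OC)c(OC)c1 | target

**Step count:** 8 steps in total; the longest linear sequence is 7 steps (steps 1, 2, 3, 4, 5, 6, 8).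

**Steps most likely to fail**

1. Step 8. Low-valent nickel may ionise the allylic C–O bond of the cinnamyl ester as it forms, or the radical may be lost to reduction or dimerisation before capture. Fallback, from 11 and 6, returning at 13: acid 11 is activated with ethyl chloroformate and Et3N in THF at −10 °C to the mixed carbonic anhydride F1, which is reduced in the same flask with NaBH4/H2O to (E)-3,4-dimethoxycinnamyl alcohol F2. F2 is then the nucleophile in a Pd-catalysed alkoxycarbonylation of iodide 6 (PdCl2(PPh3)2, CO, iPr2NEt, DMF, 50 °C), which should give 13 directly by forming the acyl C–C and ester C–O bonds instead.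

2. Step 4. The alkenyl-palladium may undergo β-acyloxy elimination to an allene, or Pd(0) may ionise the allylic angelate of substrate or product. Fallback, from 3, returning at 8: alcohol 3 is silylated (TBSCl, imidazole, DMF) to the silyl ether F3, which has no allylic leaving group. F3 is carbonylated with 7 under the same Pd/CO conditions to ester F4, the silyl group is removed with HF·pyridine in THF to give hydroxy ester F5, and F5 is angeloylated with 4 through mixed anhydride 5 as in step 3 to give 8.

3. Step 3. Activation of the acyl group may isomerise the angelate to the tiglate. Fallback, from 3, returning at 6: alcohol 3 is converted by an Appel reaction (CBr4, PPh3, CH2Cl2, 0 °C) into (Z)-1-bromo-2-iodobut-2-ene F6, and the allylic bromide is displaced by caesium angelate (4, Cs2CO3, DMF, rt). This O-alkylation of the carboxylate never activates the angeloyl carbonyl and should give 6.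

**Further compounds**
F1 | step 8 | (E)-3,4-dimethoxycinnamic ethyl carbonic anhydride | COc1ccc(/C=C/C(=O)OC(=O)OCC)cc1OC
F2 | step 8 | (E)-3-(3,4-dimethoxyphenyl)prop-2-en-1-ol | COc1ccc(/C=C/CO)cc1OC
F3 | step 4 | tert-butyl{[(Z)-2-iodobut-2-enyl]oxy}dimethylsilane | C/C=C(\I)CO[Si](C)(C)C(C)(C)C
F4 | step 4 | 2-tert-butoxy-2-oxoethyl (Z)-2-[(tert-butyldimethylsilyloxy)methyl]but-2-enoate | C/C=C(\C(=O)OCC(=O)OC(C)(C)C)CO[Si](C)(C)C(C)(C)C
F5 | step 4 | 2-tert-butoxy-2-oxoethyl (Z)-2-(hydroxymethyl)but-2-enoate | C/C=C(\C(=O)OCC(=O)OC(C)(C)C)CO
F6 | step 3 | (Z)-1-bromo-2-iodobut-2-ene | C/C=C(\I)CBr
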